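**Plan**

- Retrosynthetic cuts, in order: the C8 carboxyl back to a methyl group (allylic oxidation); C11–C12 (alkyl–alkyl Suzuki–Miyaura coupling, side chain bought with C13 in place); C9=C11 (methylenation of a C9 ketone); a helper ester on C2; C3–C4 (ring A); C10–C1 and C10–CH3 (two enolate alkylations). This leads to (R)-carvone, methyl 2-(bromomethyl)acrylate and (S)-3-bromo-2-methylpropan-1-ol.
- Enabling feature: ring B (C5–C10, with C7=C8 carrying one carbon on C8) together with C4 and its two methyls is the carvone skeleton. C4 is a fully substituted carbon on C5, so it is the tertiary radical that hydrogen-atom transfer to the carvone isopropenyl group gives, and C3 lies three atoms from C10.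
- Forward order: ring B is bought; C10 is made quaternary by methylation, then allylation with an acrylate arm; ring A closes by radical C3–C4 bond formation (ester on C2 as activating helper, removed by hydrolysis and decarboxylation); the C9 ketone is methylenated; hydroboration and cross-coupling join the chain; the C8 methyl is oxidised last.
- Stereochemistry: C5 from (R)-carvone; C10 by alkylation anti to the isopropenyl group; C9 by hydroboration anti to the axial C10 methyl; C13 from the bought bromo alcohol.

Key step: step 3

Numbering used below (drimane/labdane type): ring A = C1–C5 and C10, ring B = C5–C10; C4 carries the two methyls, C10 the angular methyl, C8 the carbon C17, C9 the chain C11–C12–C13(CH3)–C14–O.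
Assumption: compounds 7, 8 and 9 are carried as mixtures of C2 epimers, since C2 becomes a CH2 group in step 5.

**Step 1**
Reactants: 1 (R)-(−)-carvone
Product: 3 6-methylcarvone (C6 epimer mixture), via carvone lithium dienolate 2 (not isolated)
Conditions: LiN(iPr)2, THF, −78 °C; MeI, −78 to 0 °C
Reagents that add atoms: iodomethane, CI
Why: Kinetic α′-deprotonation of the enone gives the cross-conjugated lithium dienolate, which is C-methylated (enolate alkylation) at the future C10; the configuration of this center does not matter because it is re-formed in step 2.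

**Step 2**
Reactants: 3 6-methylcarvone; 4 methyl 2-(bromomethyl)acrylate
Product: 6 methyl 2-{[(1S,6S)-1,3-dimethyl-2-oxo-6-(prop-1-en-2-yl)cyclohex-3-en-1-yl]methyl}prop-2-enoate (CH2 arm trans and ring methyl cis to the isopropenyl group), via 6-methylcarvone lithium enolate 5 (not isolated)
Conditions: LiN(iPr)2, THF, −78 °C; then 4, −78 to 0 °C
Reagents that add atoms: none
Why: Enolate allylation (SN2′ addition–elimination on the bromomethyl acrylate) should create the quaternary C10 with the electrophile entering anti to the neighbouring C5 isopropenyl group, so that the CH2 arm (C1) is trans and the methyl cis to that group.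

**Step 3**
Reactants: 6 acrylate-armed carvone
Product: 7 methyl (4aS,8aS)-4,4,7,8a-tetramethyl-8-oxo-1,2,3,4,4a,5,8,8a-octahydronaphthalene-2-carboxylate (trans-fused decalin enone, CO2Me on C2, both C2 epimers)
Conditions: Fe(acac)3 (30 mol%), PhSiH3, EtOH/ethylene glycol, 60 °C
Reagents that add atoms: none
Why: Fe(acac)3 and PhSiH3 form an iron hydride that transfers a hydrogen atom to the terminal CH2 of the electron-rich isopropenyl group, giving a tertiary radical at C4 with its two methyls; this nucleophilic radical adds to the unsubstituted acrylate terminus C3, and the α-ester radical at C2 is reduced to the iron enolate and protonated by ethanol. The closest known reaction type is the iron-hydride reductive coupling of a donor alkene with a tethered acceptor alkene, that is, an intramolecular Giese addition started by hydrogen-atom transfer. Ring A closes in the 6-endo-trig mode, because both acrylate carbons C2 and C3 end up inside the new six-membered ring (C3–C4 bond). No stereocenter of the target is made at the new bond (C3 is CH2, C4 carries two methyls); the trans ring fusion follows from the trans relation of the C5 isopropenyl group and the C10 CH2 arm fixed in step 2, and the C2 center forms without control and is erased in step 5. The step needs hydrogen-atom transfer to the isopropenyl group and not to the acrylate or the enone, which the higher electron density of the 1,1-disubstituted donor alkene should secure. It also needs attack at C3 and not 5-exo attack at C2, which polarity matching and the ester-bearing, substituted C2 should secure.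

**Step 4**
Reactants: 7 decalin enone ester
Product: 8 (4aS,8aS)-4,4,7,8a-tetramethyl-8-oxo-1,2,3,4,4a,5,8,8a-octahydronaphthalene-2-carboxylic acid (both C2 epimers)
Conditions: LiOH·H2O, THF/MeOH/H2O, rt; then aqueous HCl
Reagents that add atoms: lithium hydroxide, [Li+].[OH-]
Why: Saponification of the unhindered secondary methyl ester on C2 should leave the enone and both ring-fusion centers untouched, since neither C5 nor C10 is enolisable.

**Step 5**
Reactants: 8 decalin enone acid
Product: 10 (4aS,8aS)-2,5,5,8a-tetramethyl-4a,5,6,7,8,8a-hexahydronaphthalen-1(4H)-one (trans-fused 8-methyl-7-en-9-one), via Barton ester 9 (not isolated)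
Conditions: N-hydroxypyridine-2-thione, DCC, DMAP (cat.), CH2Cl2, rt, dark; then t-BuSH, visible light, rt
Reagents that add atoms: none
Why: Barton decarboxylation: the thiohydroxamate ester fragments in a radical chain, CO2 is lost and the secondary C2 radical takes a hydrogen atom from the thiol, which removes the helper and leaves C2 as CH2.

**Step 6**
Reactants: 10 decalin enone
Product: 11 drima-7,9(11)-diene, (4aS,8aS)-2,5,5,8a-tetramethyl-1-methylidene-1,4,4a,5,6,7,8,8a-octahydronaphthalene
Conditions: Ph3PCH3Br, KOtBu, toluene, 90 °C
Reagents that add atoms: methyltriphenylphosphonium bromide, C[P+](c1ccccc1)(c1ccccc1)c1ccccc1.[Br-]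
Why: Wittig methylenation with the salt-free ylide at elevated temperature is the standard way to methylenate hindered ketones; any γ-deprotonation of the enone is reversible and touches no stereocenter.

**Step 7**
Reactants: 12 (S)-3-bromo-2-methylpropan-1-ol
Product: 13 (S)-3-bromo-2-methylpropyl 2-methylpropanoate
Conditions: isobutyryl chloride, Et3N, DMAP (cat.), CH2Cl2, 0 °C
Reagents that add atoms: 2-methylpropanoyl chloride, CC(C)C(Cl)=O
Why: Acylation of the primary alcohol installs the isobutyrate of the target at the outset and does not touch the stereocenter, which becomes C13.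

**Step 8**
Reactants: 11 drima-7,9(11)-diene; 13 (S)-3-bromo-2-methylpropyl 2-methylpropanoate
Product: 15 (2R)-2-methyl-4-[(1S,4aS,8aS)-2,5,5,8a-tetramethyl-1,4,4a,5,6,7,8,8a-octahydronaphthalen-1-yl]butyl 2-methylpropanoate (9α-H, chain equatorial), via B-alkyl-9-BBN borane 14 (not isolated)
Conditions: 9-BBN, THF, 0 °C to rt; then 13, Pd(OAc)2 (cat.), PCy3 (cat.), K3PO4·H2O, THF, rt to 40 °C
Reagents that add atoms: none
Why: 9-BBN should add to the exocyclic C9=C11 bond with boron on C11 and hydrogen delivered to C9 from the α face, away from the axial C10 methyl, which sets C9; the primary alkylborane then undergoes alkyl–alkyl Suzuki–Miyaura coupling with the primary bromide, which tolerates the ester and leaves C13 untouched.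

**Step 9**
Reactants: 15 coupled ester
Product: 16 (2R)-4-[(1R,4aS,8aS)-2-formyl-5,5,8a-trimethyl-1,4,4a,5,6,7,8,8a-octahydronaphthalen-1-yl]-2-methylbutyl 2-methylpropanoate (7-en-17-al)
Conditions: SeO2, 1,4-dioxane, reflux
Reagents that add atoms: selenium dioxide, O=[Se]=O
Why: Riley allylic oxidation (ene reaction, then [2,3]-shift) should occur at the more substituted alkene carbon C8 and there favour the methyl group over the hindered C9 methine, as is known for 8-methyl-drim-7-enes, and run on to the conjugated aldehyde.

**Step 10**
Reactants: 16 enal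
Product: 17 (1R,4aS,8aS)-5,5,8a-trimethyl-1-[(3R)-3-methyl-4-(2-methylpropanoyloxy)butyl]-1,4,4a,5,6,7,8,8a-octahydronaphthalene-2-carboxylic acid (target)
Conditions: NaClO2, NaH2PO4, 2-methyl-2-butene, t-BuOH/H2O, rt
Reagents that add atoms: sodium chlorite, [Na+].[O-]Cl=O
Why: Pinnick oxidation converts the conjugated aldehyde to the acid without moving the C7=C8 bond, epimerising C9 or cleaving the isobutyrate.

**Compound list**

1 | (R)-(−)-carvone | CC1=CC[C@@H](C(C)=C)CC1=O | starting material
2 | carvone lithium dienolate | [Li]OC1=C[C@H](C(C)=C)CC=C1C | intermediate (not isolated)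
3 | 6-methylcarvone, (5R)-2,6-dimethyl-5-(prop-1-en-2-yl)cyclohex-2-en-1-one, C6 epimer mixture | CC1=CC[C@@H](C(C)=C)C(C)C1=O | intermediate
4 | methyl 2-(bromomethyl)acrylate | C=C(CBr)C(=O)OC | starting material
5 | 6-methylcarvone lithium enolate | [Li]OC1=C(C)[C@H](C(C)=C)CC=C1C | intermediate (not isolated)
6 | methyl 2-{[(1S,6S)-1,3-dimethyl-2-oxo-6-(prop-1-en-2-yl)cyclohex-3-en-1-yl]methyl}prop-2-enoate | O=C1C(C)=CC[C@@H](C(C)=C)[C@]1(C)CC(=C)C(=O)OC | intermediate
7 | methyl (4aS,8aS)-4,4,7,8a-tetramethyl-8-oxo-1,2,3,4,4a,5,8,8a-octahydronaphthalene-2-carboxylate, C2 epimer mixture | O=C1C(C)=CC[C@H]2C(C)(C)CC(C(=O)OC)C[C@]12C | intermediate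
8 | (4aS,8aS)-4,4,7,8a-tetramethyl-8-oxo-1,2,3,4,4a,5,8,8a-octahydronaphthalene-2-carboxylic acid, C2 epimer mixture | O=C1C(C)=CC[C@H]2C(C)(C)CC(C(=O)O)C[C@]12C | intermediate
9 | Barton ester of 8 (2-thioxopyridin-1(2H)-yl ester) | O=C1C(C)=CC[C@H]2C(C)(C)CC(C(=O)ON3C=CC=CC3=S)C[C@]12C | intermediate (not isolated)
10 | (4aS,8aS)-2,5,5,8a-tetramethyl-4a,5,6,7,8,8a-hexahydronaphthalen-1(4H)-one | O=C1C(C)=CC[C@H]2C(C)(C)CCC[C@]12C | intermediate
11 | drima-7,9(11)-diene | C=C1C(C)=CC[C@H]2C(C)(C)CCC[C@]12C | intermediate
12 | (S)-3-bromo-2-methylpropan-1-ol | OC[C@H](C)CBr | starting material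
13 | (S)-3-bromo-2-methylpropyl 2-methylpropanoate | CC(C)C(=O)OC[C@H](C)CBr | intermediate
14 | B-(drim-7-en-11-yl)-9-borabicyclo[3.3.1]nonane | C1CC2CCCC(C1)B2C[C@H]1C(C)=CC[C@H]2C(C)(C)CCC[C@]12C | intermediate (not isolated)
15 | (2R)-2-methyl-4-[(1S,4aS,8aS)-2,5,5,8a-tetramethyl-1,4,4a,5,6,7,8,8a-octahydronaphthalen-1-yl]butyl 2-methylpropanoate | CC(C)C(=O)OC[C@H](C)CC[C@H]1C(C)=CC[C@H]2C(C)(C)CCC[C@]12C | intermediate
16 | (2R)-4-[(1R,4aS,8aS)-2-formyl-5,5,8a-trimethyl-1,4,4a,5,6,7,8,8a-octahydronaphthalen-1-yl]-2-methylbutyl 2-methylpropanoate | CC(C)C(=O)OC[C@H](C)CC[C@H]1C(C=O)=CC[C@H]2C(C)(C)CCC[C@]12C | intermediate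
17 | (1R,4aS,8aS)-5,5,8a-trimethyl-1-[(3R)-3-methyl-4-(2-methylpropanoyloxy)butyl]-1,4,4a,5,6,7,8,8a-octahydronaphthalene-2-carboxylic acid | CC(C)C(=O)OC[C@H](C)CC[C@H]1C(C(=O)O)=CC[C@H]2C(C)(C)CCC[C@]12C | target

**Step count and risks**

Total step count: 10. Longest linear sequence: 9 steps (steps 1–6 and 8–10 from carvone).

The three steps most likely to fail:

1. Step 8. Oxidative addition of the β-branched bromide 13 to the zerovalent palladium–PCy3 complex may be slow, so that β-hydride elimination and protodeboronation of the hindered borane 14 win. The fallback sets out from 11 and comes back at 15. Diene 11 is hydroborated as before and borane 14 is oxidised with NaOH/H2O2 to drim-7-en-11-ol F1, which Appel iodination (I2, PPh3, imidazole) converts to 11-iododrim-7-ene F2. Separately, 12 is silylated (TBSCl, imidazole) to (S)-(3-bromo-2-methylpropoxy)(tert-butyl)dimethylsilane F3, and magnesium turns this into the Grignard reagent F4. Copper-catalysed coupling of F2 with F4 (Li2CuCl4, THF, −20 °C to rt) should give the coupled silyl ether F5, Bu4NF frees the primary alcohol F6, and acylation with isobutyryl chloride and Et3N gives 15.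

2. Step 3. The iron hydride may reduce the tertiary C4 radical before it cyclises (net hydrogenation of the isopropenyl group), or hydrogen-atom transfer may go to the acrylate. The fallback sets out from 6 and comes back at 7. Markovnikov addition of HBr (HBr in AcOH, 0 °C) to the isopropenyl group gives the tertiary bromide F7. Bu3SnH with AIBN (slow addition, benzene, 80 °C) then generates the same C4 radical at a low hydride concentration, so that the 6-endo Giese closure to 7 can outrun reduction.

3. Step 6. The ylide may act as a base on the enone (γ-deprotonation) or fail to add to the carbonyl group flanked by the quaternary C10. The fallback sets out from 10 and comes back at 11 by Peterson olefination. Me3SiCH2Li with CeCl3 (THF, −78 °C) adds to the C9 carbonyl to give the β-hydroxysilane F8 (either C9 epimer), and KH in THF eliminates the silanol to give 11.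

**Further compounds**

F1 | step 8 | drim-7-en-11-ol (natural drimenol configuration) | OC[C@H]1C(C)=CC[C@H]2C(C)(C)CCC[C@]12C
F2 | step 8 | 11-iododrim-7-ene | IC[C@H]1C(C)=CC[C@H]2C(C)(C)CCC[C@]12C
F3 | step 8 | (S)-(3-bromo-2-methylpropoxy)(tert-butyl)dimethylsilane | CC(C)(C)[Si](C)(C)OC[C@H](C)CBr
F4 | step 8 | Grignard reagent from F3, [3-(tert-butyldimethylsilyloxy)-2-methylpropyl]magnesium bromide | CC(C)(C)[Si](C)(C)OC[C@H](C)C[Mg]Br
F5 | step 8 | tert-butyldimethylsilyl ether of the coupled alcohol | CC(C)(C)[Si](C)(C)OC[C@H](C)CC[C@H]1C(C)=CC[C@H]2C(C)(C)CCC[C@]12C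
F6 | step 8 | (2R)-2-methyl-4-(drim-7-en-11-yl... ring as in 15)butan-1-ol, the free alcohol of 15 | OC[C@H](C)CC[C@H]1C(C)=CC[C@H]2C(C)(C)CCC[C@]12C
F7 | step 3 | tertiary bromide from HBr addition to the isopropenyl group of 6 | O=C1C(C)=CC[C@@H](C(C)(C)Br)[C@]1(C)CC(=C)C(=O)OC
F8 | step 6 | β-hydroxysilane from addition of Me3SiCH2Li to the C9 ketone of 10 | C[Si](C)(C)CC1(O)C(C)=CC[C@H]2C(C)(C)CCC[C@]12C
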